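**Plan**
1. Retrosynthetic cuts: first the 7-O acetal, then the C2=C3 double bond (back to the isoflavanone), then the O1–C2 bond of ring C (retro-oxa-Michael), and finally C4a–C4 and C4–C3 together.
2. Enabling feature: the C4 carbonyl carbon of ring C has only two carbon neighbours, C4a of ring A and C3, which carries ring B. C4 can therefore enter as carbon monoxide between an iodide at C4a and a boron at C3 of a 1-arylvinyl unit whose =CH2 becomes C2.
3. Forward order: rings A and B are bought as benzene rings. Ring A is dressed (O-protection, CHO to OH, prenyl at C8, iodine at C4a) and ring B becomes the α-styrylboronate. The three components are joined to an open-chain aryl 1-arylvinyl ketone, and ring C, the only ring made, closes afterwards at O1–C2 and is dehydrogenated.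
4. The two ring-A oxygens appear at different stages, so they receive acetals of different lability (THP on the later O1, MOM on O7) and O1 can be freed alone.
5. Stereochemistry: the target has no stereocentre and no E/Z double bond. The centres met on the way (THP acetal carbon, C3 of the isoflavanone and of its selenide) are racemic and are erased.

Key step: step 8

Remark: the target is achiral, so "single enantiomer" is read as the constitution of the SMILES, and nothing has to be induced or resolved.

**Route**

Step 1
Reactants: 1 isovanillin (3-hydroxy-4-methoxybenzaldehyde)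
Product: 2 4-methoxy-3-(methoxymethoxy)benzaldehyde
Conditions: MOMCl, K2CO3, acetone, 0 °C → rt
Reagents that add atoms: chloromethyl methyl ether (MOMCl), COCCl
Why: Williamson-type O-alkylation of the phenoxide masks the later 7-OH as a base-stable acetal that directs lithiation and can be removed last under mild acid.

Step 2
Reactants: 2 4-methoxy-3-(methoxymethoxy)benzaldehyde
Product: 4 4-methoxy-3-(methoxymethoxy)phenol, via aryl formate 3 (not isolated)
Conditions: mCPBA, CH2Cl2, 0 °C → rt; then K2CO3 (cat.), MeOH, rt
Reagents that add atoms: 3-chloroperbenzoic acid (mCPBA), O=C(OO)c1cccc(Cl)c1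
Why: In this Baeyer–Villiger oxidation the aryl group, activated by its para-methoxy substituent, migrates in preference to hydrogen, and methanolysis of the crude formate frees the phenol oxygen that becomes O1.

Step 3
Reactants: 4 4-methoxy-3-(methoxymethoxy)phenol
Product: 5 2-[4-methoxy-3-(methoxymethoxy)phenoxy]oxane (racemic THP ether)
Conditions: 3,4-dihydro-2H-pyran, PPTS (cat.), CH2Cl2, rt
Reagents that add atoms: 3,4-dihydro-2H-pyran, C1=COCCC1
Why: Acid-catalysed tetrahydropyranylation gives a second lithiation-directing acetal that is clearly more acid-labile than MOM, and its racemic acetal carbon is lost again in step 9.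

Step 4
Reactants: 5 2-[4-methoxy-3-(methoxymethoxy)phenoxy]oxane; 6 prenyl bromide (1-bromo-3-methylbut-2-ene)
Product: 8 2-[4-methoxy-3-(methoxymethoxy)-2-(3-methylbut-2-enyl)phenoxy]oxane (racemic), via doubly flanked aryllithium 7 (not isolated)
Conditions: n-BuLi, THF, 0 °C → rt; CuI (10 mol %), then 6, −78 °C → rt
Reagents that add atoms: none
Why: Directed ortho-metalation takes the proton between the two acetal oxygens, which both coordinate lithium, and copper-catalysed SN2 allylation at the primary carbon of prenyl bromide places the unrearranged prenyl group at the later C8.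

Step 5
Reactants: 8 2-[4-methoxy-3-(methoxymethoxy)-2-(3-methylbut-2-enyl)phenoxy]oxane
Product: 10 2-[6-iodo-4-methoxy-3-(methoxymethoxy)-2-(3-methylbut-2-enyl)phenoxy]oxane (racemic), via second aryllithium 9 (not isolated)
Conditions: s-BuLi, TMEDA, THF, −78 °C; then I2, THF, −78 °C → rt; aq. Na2S2O3
Reagents that add atoms: iodine, II
Why: In this second directed ortho-metalation the acetal-type OTHP group outranks OMe as director, so of the two remaining ring protons the one next to OTHP (the later C4a) should be removed under kinetic control, and the iodine quench fixes the halide without an electrophile meeting the prenyl double bond for long.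

Step 6
Reactants: 11 3',4'-dimethoxyacetophenone
Product: 13 1-(3,4-dimethoxyphenyl)vinyl trifluoromethanesulfonate, via potassium enolate 12 (not isolated)
Conditions: KHMDS, THF, −78 °C; PhNTf2, −78 → 0 °C
Reagents that add atoms: N-phenylbis(trifluoromethanesulfonimide) (PhNTf2), O=S(=O)(N(c1ccccc1)S(=O)(=O)C(F)(F)F)C(F)(F)F
Why: O-Sulfonylation of the only possible enolate of a methyl aryl ketone with a mild triflyl donor is the standard entry to 1-arylvinyl triflates.

Step 7
Reactants: 13 1-(3,4-dimethoxyphenyl)vinyl trifluoromethanesulfonate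
Product: 14 2-[1-(3,4-dimethoxyphenyl)vinyl]-4,4,5,5-tetramethyl-1,3,2-dioxaborolane
Conditions: B2pin2, PdCl2(PPh3)2 (3 mol %), PPh3 (6 mol %), KOPh, toluene, 50 °C
Reagents that add atoms: bis(pinacolato)diboron, CC1(C)OB(OC1(C)C)B1OC(C)(C)C(C)(C)O1
Why: Miyaura borylation of an alkenyl triflate exchanges C–OTf for C–B at the same carbon, and the phenoxide base at low temperature suppresses follow-up coupling of the product with unreacted triflate.

Step 8
Reactants: 10 2-[6-iodo-4-methoxy-3-(methoxymethoxy)-2-(3-methylbut-2-enyl)phenoxy]oxane; 14 2-[1-(3,4-dimethoxyphenyl)vinyl]-4,4,5,5-tetramethyl-1,3,2-dioxaborolane; 15 carbon monoxide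
Product: 16 2-(3,4-dimethoxyphenyl)-1-[5-methoxy-4-(methoxymethoxy)-3-(3-methylbut-2-enyl)-2-(oxan-2-yloxy)phenyl]prop-2-en-1-one (racemic at the THP carbon)
Conditions: CO (3 bar), PdCl2(dppf) (5 mol %), K2CO3, H2O (5 equiv), BHT (trace), anisole, 80 °C
Reagents that add atoms: none
Why: Pd(0) inserts into the C4a–I bond of 10, CO (15) undergoes migratory insertion to an aroylpalladium(II) iodide, the carbonate/water-activated boronate 14 hands over its α-styryl group, and reductive elimination releases 16, so C4a–C4 and C4–C3 form in one operation. The closest known reaction type is the carbonylative Suzuki–Miyaura coupling of aryl iodides with alkenylboron reagents to aryl vinyl ketones, here applied to new partners. No ring closes and no stereocentre is formed, and the product is the open-chain ketone whose exocyclic =CH2 is the later C2, within reach of the still masked O1. The selectivity required is carbonylation ahead of direct aryl–vinyl coupling: the electron-rich, ortho-alkoxy arylpalladium species takes up CO quickly, the CO overpressure keeps it saturated, and the hindered 1,1-disubstituted pinacol boronate transmetalates slowly enough to meet the acyl complex rather than the aryl complex. The medium is weakly basic and contains neither acid nor oxidant, so the prenyl double bond and both acetals stay untouched, while BHT and the moderate temperature hold back polymerisation of the enone.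

Step 9
Reactants: 16 2-(3,4-dimethoxyphenyl)-1-[5-methoxy-4-(methoxymethoxy)-3-(3-methylbut-2-enyl)-2-(oxan-2-yloxy)phenyl]prop-2-en-1-one
Product: 18 (±)-3-(3,4-dimethoxyphenyl)-6-methoxy-7-(methoxymethoxy)-8-(3-methylbut-2-enyl)chroman-4-one, via free ortho-hydroxy enone 17 (not isolated)
Conditions: PPTS (cat.), MeOH, rt; then Et3N (cat.), rt
Reagents that add atoms: none
Why: Mild acetal exchange removes only the THP group, and the liberated ortho-phenol adds to the α-aryl enone in a 6-endo-trig oxa-Michael reaction, the closure known from isoflavanone syntheses that pass through α-methylene 2-hydroxydeoxybenzoins; C3 forms racemic and is erased in step 11.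

Step 10
Reactants: 18 (±)-3-(3,4-dimethoxyphenyl)-6-methoxy-7-(methoxymethoxy)-8-(3-methylbut-2-enyl)chroman-4-one
Product: 20 (±)-3-(3,4-dimethoxyphenyl)-6-methoxy-7-(methoxymethoxy)-8-(3-methylbut-2-enyl)-3-(phenylselanyl)chroman-4-one, via lithium enolate 19 (not isolated)
Conditions: LiHMDS, THF, −78 °C; PhSeCl (1.0 equiv), THF, −78 °C
Reagents that add atoms: benzeneselenenyl chloride, Cl[Se]c1ccccc1
Why: In this α-selenenylation of a ketone enolate, C3 is the only enolisable and also benzylic position, and at −78 °C the enolate should consume one equivalent of PhSeCl far faster than the trisubstituted prenyl alkene can.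

Step 11
Reactants: 20 (±)-3-(3,4-dimethoxyphenyl)-6-methoxy-7-(methoxymethoxy)-8-(3-methylbut-2-enyl)-3-(phenylselanyl)chroman-4-one
Product: 22 3-(3,4-dimethoxyphenyl)-6-methoxy-7-(methoxymethoxy)-8-(3-methylbut-2-enyl)-4H-chromen-4-one, via selenoxide 21 (not isolated)
Conditions: NaIO4 (2.5 equiv), THF/MeOH/H2O, 0 °C → rt
Reagents that add atoms: none
Why: In this selenoxide syn-elimination the only β-hydrogens are at C2, so C2=C3 is the sole outcome; periodate leaves the prenyl alkene alone, and its excess carries the selenenic acid on to the seleninic acid before it can add to that alkene.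

Step 12
Reactants: 22 3-(3,4-dimethoxyphenyl)-6-methoxy-7-(methoxymethoxy)-8-(3-methylbut-2-enyl)-4H-chromen-4-one
Product: 23 3-(3,4-dimethoxyphenyl)-7-hydroxy-6-methoxy-8-(3-methylbut-2-enyl)-4H-chromen-4-one (target)
Conditions: HCl (cat.), MeOH, 40 °C
Reagents that add atoms: none
Why: Acid-catalysed acetal exchange of an aryl MOM ether in methanol is routinely used next to ortho-prenyl groups in flavonoid work, and the weakly nucleophilic vinylogous-acid 7-OH should not add to the prenyl double bond under such mild conditions.

**Compound list**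
1 | isovanillin (3-hydroxy-4-methoxybenzaldehyde) | O=Cc1ccc(OC)c(O)c1 | starting material
2 | 4-methoxy-3-(methoxymethoxy)benzaldehyde | COCOc1cc(C=O)ccc1OC | intermediate
3 | 4-methoxy-3-(methoxymethoxy)phenyl formate | COCOc1cc(OC=O)ccc1OC | intermediate
4 | 4-methoxy-3-(methoxymethoxy)phenol | COCOc1cc(O)ccc1OC | intermediate
5 | 2-[4-methoxy-3-(methoxymethoxy)phenoxy]oxane (racemic) | COCOc1cc(OC2CCCCO2)ccc1OC | intermediate
6 | prenyl bromide (1-bromo-3-methylbut-2-ene) | CC(C)=CCBr | starting material
7 | [3-methoxy-2-(methoxymethoxy)-6-(oxan-2-yloxy)phenyl]lithium | [Li]c1c(OCOC)c(OC)ccc1OC1CCCCO1 | intermediate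
8 | 2-[4-methoxy-3-(methoxymethoxy)-2-(3-methylbut-2-enyl)phenoxy]oxane (racemic) | COCOc1c(OC)ccc(OC2CCCCO2)c1CC=C(C)C | intermediate
9 | [5-methoxy-4-(methoxymethoxy)-3-(3-methylbut-2-enyl)-2-(oxan-2-yloxy)phenyl]lithium | COCOc1c(OC)cc([Li])c(OC2CCCCO2)c1CC=C(C)C | intermediate
10 | 2-[6-iodo-4-methoxy-3-(methoxymethoxy)-2-(3-methylbut-2-enyl)phenoxy]oxane (racemic) | COCOc1c(OC)cc(I)c(OC2CCCCO2)c1CC=C(C)C | intermediate
11 | 3',4'-dimethoxyacetophenone | CC(=O)c1ccc(OC)c(OC)c1 | starting material
12 | potassium 1-(3,4-dimethoxyphenyl)ethenolate | C=C(O[K])c1ccc(OC)c(OC)c1 | intermediate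
13 | 1-(3,4-dimethoxyphenyl)vinyl trifluoromethanesulfonate | C=C(OS(=O)(=O)C(F)(F)F)c1ccc(OC)c(OC)c1 | intermediate
14 | 2-[1-(3,4-dimethoxyphenyl)vinyl]-4,4,5,5-tetramethyl-1,3,2-dioxaborolane | C=C(B1OC(C)(C)C(C)(C)O1)c1ccc(OC)c(OC)c1 | intermediate
15 | carbon monoxide | [C-]#[O+] | starting material
16 | 2-(3,4-dimethoxyphenyl)-1-[5-methoxy-4-(methoxymethoxy)-3-(3-methylbut-2-enyl)-2-(oxan-2-yloxy)phenyl]prop-2-en-1-one (racemic) | C=C(C(=O)c1cc(OC)c(OCOC)c(CC=C(C)C)c1OC1CCCCO1)c1ccc(OC)c(OC)c1 | intermediate
17 | 2-(3,4-dimethoxyphenyl)-1-[2-hydroxy-5-methoxy-4-(methoxymethoxy)-3-(3-methylbut-2-enyl)phenyl]prop-2-en-1-one | C=C(C(=O)c1cc(OC)c(OCOC)c(CC=C(C)C)c1O)c1ccc(OC)c(OC)c1 | intermediate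
18 | (±)-3-(3,4-dimethoxyphenyl)-6-methoxy-7-(methoxymethoxy)-8-(3-methylbut-2-enyl)chroman-4-one | COCOc1c(OC)cc2c(c1CC=C(C)C)OCC(c1ccc(OC)c(OC)c1)C2=O | intermediate
19 | lithium enolate of 18 (2H-chromen-4-olate) | COCOc1c(OC)cc2c(c1CC=C(C)C)OCC(c1ccc(OC)c(OC)c1)=C2O[Li] | intermediate
20 | (±)-3-(3,4-dimethoxyphenyl)-6-methoxy-7-(methoxymethoxy)-8-(3-methylbut-2-enyl)-3-(phenylselanyl)chroman-4-one | COCOc1c(OC)cc2c(c1CC=C(C)C)OCC([Se]c1ccccc1)(c1ccc(OC)c(OC)c1)C2=O | intermediate
21 | selenoxide of 20 (3-benzeneseleninyl compound, mixture of stereoisomers) | COCOc1c(OC)cc2c(c1CC=C(C)C)OCC([Se](=O)c1ccccc1)(c1ccc(OC)c(OC)c1)C2=O | intermediate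
22 | 3-(3,4-dimethoxyphenyl)-6-methoxy-7-(methoxymethoxy)-8-(3-methylbut-2-enyl)-4H-chromen-4-one | COCOc1c(OC)cc2c(c1CC=C(C)C)occ(-c1ccc(OC)c(OC)c1)c2=O | intermediate
23 | 3-(3,4-dimethoxyphenyl)-7-hydroxy-6-methoxy-8-(3-methylbut-2-enyl)-4H-chromen-4-one (achiral) | COc1ccc(-c2coc3c(CC=C(C)C)c(O)c(OC)cc3c2=O)cc1OC | target

**Step count**
- Total step count: 12.
- Longest linear sequence: 10 steps (steps 1–5 and 8–12, from isovanillin). Steps 6 and 7 form the short branch.

**Steps most likely to fail**

Step 8. Several processes could compete: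
- coupling without CO uptake;
- protodeboronation of the hindered α-styrylboronate;
- capture of the aroylpalladium species by water or hydroxide;
- consumption of the enone by polymerisation or conjugate addition in the hot basic medium.

The fallback keeps CO as C4 but forms the two bonds one after the other. It sets out from 10, 15 and 11 and comes back at 16. Palladium/Xantphos aminocarbonylation of 10 under CO (1 atm) with N,O-dimethylhydroxylamine hydrochloride and K2CO3 in toluene should give the Weinreb amide F1. Separately, 11 is condensed with 2,4,6-triisopropylbenzenesulfonyl hydrazide to the trisylhydrazone F2. A Shapiro reaction (n-BuLi, THF, −78 → 0 °C) converts it into 1-(3,4-dimethoxyphenyl)vinyllithium F3. Addition of this to the amide at −78 °C stops after one addition, so the sensitive enone 16 is released only in the cold quench and never meets base and heat.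

Step 5. Deprotonation at the benzylic and allylic CH2 of the prenyl chain, or next to the methoxy group, could erode the regiocontrol of the metalation. The fallback replaces deprotonation by electrophilic aromatic substitution. It sets out from 8 and comes back at 10. NIS in MeCN at 0 °C, in the dark and over solid NaHCO3, should iodinate the only ring position that is activated twice, ortho to OTHP and para to OMOM. This fallback makes no compound outside the list (entry F0).

Step 10. Three processes could intervene:
- ring opening of the β-aryloxy enolate by retro-oxa-Michael reaction;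
- slow C–Se bond formation at the fully substituted C3;
- attack of the selenium electrophile on the prenyl double bond.

The fallback avoids both the free enolate and selenium. It sets out from 18 and comes back at 22, so steps 10 and 11 both drop out. Soft enolisation with TMSOTf/Et3N in CH2Cl2 at 0 °C should give the trimethylsilyl enol ether F4. Saegusa–Ito oxidation with Pd(OAc)2 in MeCN at rt then installs C2=C3 by β-hydride elimination from the palladium enolate.

**Further compounds**
F1 | step 8 | N,5-dimethoxy-4-(methoxymethoxy)-N-methyl-3-(3-methylbut-2-enyl)-2-(oxan-2-yloxy)benzamide (racemic) | CON(C)C(=O)c1cc(OC)c(OCOC)c(CC=C(C)C)c1OC1CCCCO1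
F2 | step 8 | (E)-N'-[1-(3,4-dimethoxyphenyl)ethylidene]-2,4,6-triisopropylbenzenesulfonohydrazide | C/C(=N\NS(=O)(=O)c1c(C(C)C)cc(C(C)C)cc1C(C)C)c1ccc(OC)c(OC)c1
F3 | step 8 | [1-(3,4-dimethoxyphenyl)vinyl]lithium | [Li]C(=C)c1ccc(OC)c(OC)c1
F0 | step 5 | none | none
F4 | step 10 | [3-(3,4-dimethoxyphenyl)-6-methoxy-7-(methoxymethoxy)-8-(3-methylbut-2-enyl)-2H-chromen-4-yl]oxy-trimethylsilane | COCOc1c(OC)cc2c(c1CC=C(C)C)OCC(c1ccc(OC)c(OC)c1)=C2O[Si](C)(C)C
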